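Ring carbons: Ca carries the tetraenyl chain, Cb the CH2OH, Cc is quaternary. The C40 alcohol is cut at the two CH2–CH= bonds nearest the cyclopropane: C2–C3 of the trienyl chain on Cc and C4–C5 of the tetraenyl chain on Ca. Both cuts release the same (E,E)-C14 alkenyl terminus, and in both the carbon that becomes a radical lies outside cyclopropylcarbinyl reach of the three-membered ring. One nickel-electrocatalytic operation therefore joins a C12 core twice to one C14 alkenyl iodide. The core is a bis(N-hydroxyphthalimide) ester with a propanoate arm on Cc, an (E)-4-methylpent-4-enoate arm on Ca and Cb–CH2OH as silyl ether; its stereocentres come from one enantioselective intramolecular cyclopropanation.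

Key step: step 17

Remark: the dirhodium carboxamidate is defined as the enantiomer that gives the (1R,5S) lactone series with 6; lactol 8 and diol 10 are carried as epimer mixtures at the carbinol carbon, which step 9 removes.

Step 1
Reactants: 1 (tert-butyldimethylsilyloxy)acetaldehyde; 2 ethyl 2-(triphenylphosphoranylidene)propanoate
Product: 3 ethyl (E)-4-[(tert-butyldimethylsilyl)oxy]-2-methylbut-2-enoate
Conditions: CH2Cl2, rt
Reagents that add atoms: none
Why: Wittig olefination with a stabilised α-methyl ylide should give the E-trisubstituted enoate under the usual thermodynamic control of such ylides, and the silyl ether is inert.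

Step 2
Reactants: 3 ethyl (E)-4-[(tert-butyldimethylsilyl)oxy]-2-methylbut-2-enoate
Product: 4 (E)-4-[(tert-butyldimethylsilyl)oxy]-2-methylbut-2-en-1-ol
Conditions: i-Bu2AlH (2.2 equiv), CH2Cl2, −78 °C; Rochelle salt work-up
Reagents that add atoms: none
Why: 1,2-Reduction of the enoate by i-Bu2AlH at low temperature should stop cleanly at the allylic alcohol without touching the alkene geometry or the silyl ether.

Step 3
Reactants: 4 (E)-4-[(tert-butyldimethylsilyl)oxy]-2-methylbut-2-en-1-ol
Product: 5 (E)-4-[(tert-butyldimethylsilyl)oxy]-2-methylbut-2-en-1-yl bromoacetate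
Conditions: BrCH2COBr, NaHCO3, MeCN, 0 °C
Reagents that add atoms: bromoacetyl bromide, O=C(Br)CBr
Why: Acylation of the primary allylic alcohol by the acid bromide under NaHCO3 buffering is fast and mild enough to leave the silyl ether and the alkene untouched.

Step 4
Reactants: 5 (E)-4-[(tert-butyldimethylsilyl)oxy]-2-methylbut-2-en-1-yl bromoacetate
Product: 6 (E)-4-[(tert-butyldimethylsilyl)oxy]-2-methylbut-2-en-1-yl diazoacetate
Conditions: TsNHNHTs, DBU, THF, 0 °C
Reagents that add atoms: N,N'-ditosylhydrazine, Cc1ccc(cc1)S(=O)(=O)NNS(=O)(=O)c1ccc(C)cc1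
Why: Diazoacetate formation from a bromoacetate: the ditosylhydrazine anion displaces bromide (SN2) and DBU then expels two sulfinate ions to unveil the diazo group under conditions that ester and silyl ether tolerate.

Step 5
Reactants: 6 (E)-4-[(tert-butyldimethylsilyl)oxy]-2-methylbut-2-en-1-yl diazoacetate
Product: 7 (1R,5S,6R)-6-{[(tert-butyldimethylsilyl)oxy]methyl}-5-methyl-3-oxabicyclo[3.1.0]hexan-2-one (C1 = Ca, C5 = Cc, C6 = Cb, silyloxymethyl exo)
Conditions: Rh2(MPPIM)4 (1 mol%, its enantiomer chosen for (1R,5S,6R)-7), CH2Cl2, reflux, slow addition of 6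
Reagents that add atoms: none
Why: Intramolecular cyclopropanation of an allylic diazoacetate by a rhodium carbene under a chiral dirhodium carboxamidate, dirhodium tetrakis[methyl 2-oxo-1-(3-phenylpropanoyl)imidazolidine-4-carboxylate]: the concerted syn addition turns the E geometry into CH2OTBS cis to the Cc methyl and trans to the lactone CH2, the five-membered lactone forces the Ca carbonyl and the Cc CH2 onto one face, and the ligand sphere selects the alkene face and so the absolute configuration of all three centres.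

Step 6
Reactants: 7 (1R,5S,6R)-6-{[(tert-butyldimethylsilyl)oxy]methyl}-5-methyl-3-oxabicyclo[3.1.0]hexan-2-one
Product: 8 (1R,5S,6R)-6-{[(tert-butyldimethylsilyl)oxy]methyl}-5-methyl-3-oxabicyclo[3.1.0]hexan-2-ol (both C2 epimers)
Conditions: i-Bu2AlH (1.1 equiv), CH2Cl2, −78 °C
Reagents that add atoms: none
Why: Partial reduction of a γ-lactone by i-Bu2AlH at −78 °C stops at the aluminium hemiacetal, so the lactol should form without over-reduction and without touching the ring stereocentres.

Step 7
Reactants: 8 lactol; 9 isopropenylmagnesium bromide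
Product: 10 {(1S,2R,3R)-2-{[(tert-butyldimethylsilyl)oxy]methyl}-3-(1-hydroxy-2-methylprop-2-en-1-yl)-1-methylcyclopropyl}methanol (C1 = Cc, C2 = Cb, C3 = Ca; both carbinol epimers)
Conditions: 9 (3.5 equiv), THF, 0 °C → rt; aq. NH4Cl
Reagents that add atoms: none
Why: Grignard addition to the open hydroxy-aldehyde form of the lactol (the first equivalent deprotonates it) should give the allylic carbinol as an inconsequential epimer mixture, and the Ca centre is not at risk because its configuration, trans to CH2OTBS, is already the less crowded one.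

Step 8
Reactants: 10 diol
Product: 11 {(1S,2R,3R)-2-{[(tert-butyldimethylsilyl)oxy]methyl}-3-(1-hydroxy-2-methylprop-2-en-1-yl)-1-methylcyclopropyl}methyl acetate
Conditions: AcCl (1.05 equiv), 2,4,6-collidine, CH2Cl2, −78 °C
Reagents that add atoms: acetyl chloride, CC(=O)Cl
Why: Kinetically selective acetylation of the unhindered primary hydroxyl over the hindered secondary allylic one at −78 °C masks Cc–CH2OH for the rearrangement that follows.

Step 9
Reactants: 11 monoacetate; 12 triethyl orthoacetate
Product: 13 ethyl (E)-5-[(1R,2R,3R)-2-(acetoxymethyl)-3-{[(tert-butyldimethylsilyl)oxy]methyl}-2-methylcyclopropyl]-4-methylpent-4-enoate (cyclopropyl C1 = Ca, C2 = Cc, C3 = Cb)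
Conditions: 12 (10 equiv), EtCO2H (0.1 equiv), 135 °C, EtOH distilled off
Reagents that add atoms: none
Why: Johnson–Claisen rearrangement: the mixed ketene acetal of the secondary allylic alcohol rearranges through a chair transition state with the cyclopropyl group pseudo-equatorial, which sets the E-trisubstituted alkene and erases the carbinol centre, while the still saturated Cc substituent keeps the ring free of any divinylcyclopropane-type [3,3] shift at this temperature.

Step 10
Reactants: 13 acetoxy ester
Product: 14 ethyl (E)-5-[(1R,2R,3R)-3-{[(tert-butyldimethylsilyl)oxy]methyl}-2-(hydroxymethyl)-2-methylcyclopropyl]-4-methylpent-4-enoate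
Conditions: K2CO3, EtOH, rt
Reagents that add atoms: none
Why: Carbonate-catalysed transesterification in ethanol removes the primary acetate as ethyl acetate, while exchange at the ethyl ester is degenerate and the silyl ether is stable to the mild base.

Step 11
Reactants: 14 hydroxy ester; 15 ethyl (triphenylphosphoranylidene)acetate
Product: 17 ethyl (E)-5-[(1R,2R,3R)-3-{[(tert-butyldimethylsilyl)oxy]methyl}-2-[(E)-3-ethoxy-3-oxoprop-1-en-1-yl]-2-methylcyclopropyl]-4-methylpent-4-enoate, via cyclopropanecarbaldehyde 16 (not isolated)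
Conditions: Dess–Martin periodinane (1.5 equiv), 15 (2.5 equiv), CH2Cl2, 0 °C → rt
Reagents that add atoms: none
Why: Dess–Martin oxidation run in the presence of the stabilised ylide traps the aldehyde as it forms, so the cis-formyl/alkenyl cyclopropane never accumulates, and the Wittig reaction should give the E-enoate without touching the quaternary Cc centre.

Step 12
Reactants: 17 enoate diester
Product: 18 ethyl (E)-5-[(1R,2R,3R)-3-{[(tert-butyldimethylsilyl)oxy]methyl}-2-(3-ethoxy-3-oxopropyl)-2-methylcyclopropyl]-4-methylpent-4-enoate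
Conditions: Cu(OAc)2 (5 mol%), 1,2-bis(diphenylphosphino)benzene (5 mol%), (EtO)2MeSiH (2 equiv), t-BuOH (2 equiv), toluene, rt
Reagents that add atoms: none
Why: Copper hydride conjugate reduction delivers hydride to the β-carbon of the enoate only (no radical arises next to the ring), leaving the trisubstituted alkene, both esters and the cyclopropane intact, and it runs at room temperature, below the range in which this cis-dialkenylcyclopropane with a fully substituted alkene terminus could undergo a Cope shift.

Step 13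
Reactants: 18 diester
Product: 19 (E)-5-[(1R,2R,3R)-3-{[(tert-butyldimethylsilyl)oxy]methyl}-2-(2-carboxyethyl)-2-methylcyclopropyl]-4-methylpent-4-enoic acid
Conditions: LiOH·H2O, THF/EtOH/H2O, rt; then 1 M HCl to pH 4, 0 °C
Reagents that add atoms: lithium hydroxide, [Li+].[OH-]
Why: Saponification of both unhindered ethyl esters by hydroxide is routine, and the brief, mild acidification keeps the primary silyl ether.

Step 14
Reactants: 19 diacid; 20 N-hydroxyphthalimide
Product: 21 1,3-dioxoisoindolin-2-yl (E)-5-[(1R,2R,3R)-3-{[(tert-butyldimethylsilyl)oxy]methyl}-2-{3-[(1,3-dioxoisoindolin-2-yl)oxy]-3-oxopropyl}-2-methylcyclopropyl]-4-methylpent-4-enoate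
Conditions: 20 (2.4 equiv), N,N'-diisopropylcarbodiimide (2.4 equiv), DMAP (0.1 equiv), CH2Cl2, rt
Reagents that add atoms: none
Why: Carbodiimide-mediated (Steglich-type) esterification with N-hydroxyphthalimide converts both acids to redox-active esters under neutral conditions that leave silyl ether and alkene alone.

Step 15
Reactants: 22 1-(trimethylsilyl)propyne; 23 (E)-geranyl bromide
Product: 26 (E)-6,10-dimethylundeca-5,9-dien-1-yne, via lithiated silylpropyne 24 (not isolated), via silylated enyne 25 (not isolated)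
Conditions: n-BuLi, THF, −78 °C; 23, −78 → 0 °C; then MeOH, K2CO3, rt
Reagents that add atoms: none
Why: Propargylic lithiation of 1-(trimethylsilyl)propyne and SN2 alkylation by the primary allylic bromide (the silyl group disfavours the allenyl product, the E-alkene is untouched), followed by methanolysis of the C–Si bond, should give the terminal enyne in one pot.

Step 16
Reactants: 26 (E)-6,10-dimethylundeca-5,9-dien-1-yne
Product: 28 (1E,5E)-1-iodo-2,6,10-trimethylundeca-1,5,9-triene, via alkenylalane 27 (not isolated)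
Conditions: Me3Al (2 equiv), Cp2ZrCl2 (0.25 equiv), CH2Cl2, 0 °C → rt; then I2, THF, −30 → 0 °C
Reagents that add atoms: trimethylaluminium, C[Al](C)C; iodine, II
Why: Zirconium-catalysed carboalumination (Negishi) adds methyl and aluminium syn across the terminal alkyne with aluminium at the terminus, and iodinolysis with retention gives the E-alkenyl iodide while the trisubstituted alkenes do not react.

Step 17
Reactants: 21 bis(N-hydroxyphthalimide) ester; 28 (1E,5E)-1-iodo-2,6,10-trimethylundeca-1,5,9-triene
Product: 29 tert-butyldimethyl{[(1R,2R,3R)-2-methyl-3-[(1E,5E,9E)-2,6,10,14-tetramethylpentadeca-1,5,9,13-tetraen-1-yl]-2-[(3E,7E)-4,8,12-trimethyltrideca-3,7,11-trien-1-yl]cyclopropyl]methoxy}silane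
Conditions: 28 (4 equiv), NiCl2·glyme (40 mol%), 2,2'-bipyridine (40 mol%), AgNO3 (0.6 equiv), DMF, Mg anode, reticulated vitreous carbon cathode, constant current (about 6 F per mol of 21), rt
Reagents that add atoms: none
Why: Cathodic reduction, with the magnesium anode as electron source, holds bipyridine-ligated nickel in a low-valent state that adds oxidatively to the C–I bond of 28 with retention of alkene geometry; single-electron transfer to each phthalimide ester releases phthalimide anion, CO2 and a primary alkyl radical, which the alkenylnickel halide captures before reductive elimination forms the CH2–CH= bond. The closest known reaction type is the nickel-electrocatalytic decarboxylative alkenylation of redox-active esters with alkenyl halides used to assemble polyene terpenoid chains, run here at both ester termini of one molecule. No ring is closed and no stereocentre is formed, so the three ring centres set in step 5 are spectators. The step needs retention of the E geometry, which the stereoretentive two-electron steps at nickel secure, and radical capture that outruns rearrangement. The ring cannot open because neither radical is cyclopropylcarbinyl: the Cc-arm radical sits on the second carbon from the ring, and the Ca-arm radical is homoallylic, with a slow and reversible 3-exo closure. The one competing path is 5-exo attack of the Cc-arm radical on the Ca–CH=C(CH3) alkene held cis to it, which the high nickel loading and the excess of 28 are chosen to suppress by raising the rate of capture.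

Step 18
Reactants: 29 silyl ether of the target
Product: 30 [(1R,2R,3R)-2-methyl-3-[(1E,5E,9E)-2,6,10,14-tetramethylpentadeca-1,5,9,13-tetraen-1-yl]-2-[(3E,7E)-4,8,12-trimethyltrideca-3,7,11-trien-1-yl]cyclopropyl]methanol
Conditions: TBAF, THF, 0 °C → rt
Reagents that add atoms: none
Why: Fluoride-mediated cleavage of the silyl ether is chosen because the product is a cyclopropylcarbinol that acid would ionise, whereas the basic fluoride conditions leave the ring and the polyene chains untouched.

Compound list
1 | (tert-butyldimethylsilyloxy)acetaldehyde | O=CCO[Si](C)(C)C(C)(C)C | starting material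
2 | ethyl 2-(triphenylphosphoranylidene)propanoate | CCOC(=O)C(C)=P(c1ccccc1)(c1ccccc1)c1ccccc1 | starting material
3 | ethyl (E)-4-[(tert-butyldimethylsilyl)oxy]-2-methylbut-2-enoate | CCOC(=O)/C(C)=C/CO[Si](C)(C)C(C)(C)C | intermediate
4 | (E)-4-[(tert-butyldimethylsilyl)oxy]-2-methylbut-2-en-1-ol | OC/C(C)=C/CO[Si](C)(C)C(C)(C)C | intermediate
5 | (E)-4-[(tert-butyldimethylsilyl)oxy]-2-methylbut-2-en-1-yl bromoacetate | BrCC(=O)OC/C(C)=C/CO[Si](C)(C)C(C)(C)C | intermediate
6 | (E)-4-[(tert-butyldimethylsilyl)oxy]-2-methylbut-2-en-1-yl diazoacetate | [N-]=[N+]=CC(=O)OC/C(C)=C/CO[Si](C)(C)C(C)(C)C | intermediate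
7 | (1R,5S,6R)-6-{[(tert-butyldimethylsilyl)oxy]methyl}-5-methyl-3-oxabicyclo[3.1.0]hexan-2-one | O=C1[C@@H]2[C@@H](CO[Si](C)(C)C(C)(C)C)[C@]2(C)CO1 | intermediate
8 | (1R,5S,6R)-6-{[(tert-butyldimethylsilyl)oxy]methyl}-5-methyl-3-oxabicyclo[3.1.0]hexan-2-ol (C2 epimers) | OC1[C@@H]2[C@@H](CO[Si](C)(C)C(C)(C)C)[C@]2(C)CO1 | intermediate
9 | isopropenylmagnesium bromide | C=C(C)[Mg]Br | starting material
10 | {(1S,2R,3R)-2-{[(tert-butyldimethylsilyl)oxy]methyl}-3-(1-hydroxy-2-methylprop-2-en-1-yl)-1-methylcyclopropyl}methanol (carbinol epimers) | C=C(C)C(O)[C@@H]1[C@@H](CO[Si](C)(C)C(C)(C)C)[C@]1(C)CO | intermediate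
11 | {(1S,2R,3R)-2-{[(tert-butyldimethylsilyl)oxy]methyl}-3-(1-hydroxy-2-methylprop-2-en-1-yl)-1-methylcyclopropyl}methyl acetate (carbinol epimers) | C=C(C)C(O)[C@@H]1[C@@H](CO[Si](C)(C)C(C)(C)C)[C@]1(C)COC(C)=O | intermediate
12 | triethyl orthoacetate | CC(OCC)(OCC)OCC | starting material
13 | ethyl (E)-5-[(1R,2R,3R)-2-(acetoxymethyl)-3-{[(tert-butyldimethylsilyl)oxy]methyl}-2-methylcyclopropyl]-4-methylpent-4-enoate | CCOC(=O)CC/C(C)=C/[C@@H]1[C@@H](CO[Si](C)(C)C(C)(C)C)[C@]1(C)COC(C)=O | intermediate
14 | ethyl (E)-5-[(1R,2R,3R)-3-{[(tert-butyldimethylsilyl)oxy]methyl}-2-(hydroxymethyl)-2-methylcyclopropyl]-4-methylpent-4-enoate | CCOC(=O)CC/C(C)=C/[C@@H]1[C@@H](CO[Si](C)(C)C(C)(C)C)[C@]1(C)CO | intermediate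
15 | ethyl (triphenylphosphoranylidene)acetate | CCOC(=O)C=P(c1ccccc1)(c1ccccc1)c1ccccc1 | starting material
16 | ethyl (E)-5-[(1R,2R,3R)-3-{[(tert-butyldimethylsilyl)oxy]methyl}-2-formyl-2-methylcyclopropyl]-4-methylpent-4-enoate | CCOC(=O)CC/C(C)=C/[C@@H]1[C@@H](CO[Si](C)(C)C(C)(C)C)[C@]1(C)C=O | intermediate
17 | ethyl (E)-5-[(1R,2R,3R)-3-{[(tert-butyldimethylsilyl)oxy]methyl}-2-[(E)-3-ethoxy-3-oxoprop-1-en-1-yl]-2-methylcyclopropyl]-4-methylpent-4-enoate | CCOC(=O)CC/C(C)=C/[C@@H]1[C@@H](CO[Si](C)(C)C(C)(C)C)[C@]1(C)/C=C/C(=O)OCC | intermediate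
18 | ethyl (E)-5-[(1R,2R,3R)-3-{[(tert-butyldimethylsilyl)oxy]methyl}-2-(3-ethoxy-3-oxopropyl)-2-methylcyclopropyl]-4-methylpent-4-enoate | CCOC(=O)CC/C(C)=C/[C@@H]1[C@@H](CO[Si](C)(C)C(C)(C)C)[C@]1(C)CCC(=O)OCC | intermediate
19 | (E)-5-[(1R,2R,3R)-3-{[(tert-butyldimethylsilyl)oxy]methyl}-2-(2-carboxyethyl)-2-methylcyclopropyl]-4-methylpent-4-enoic acid | OC(=O)CC/C(C)=C/[C@@H]1[C@@H](CO[Si](C)(C)C(C)(C)C)[C@]1(C)CCC(=O)O | intermediate
20 | N-hydroxyphthalimide | ON1C(=O)c2ccccc2C1=O | starting material
21 | bis(1,3-dioxoisoindolin-2-yl) ester of 19 | O=C(CC/C(C)=C/[C@@H]1[C@@H](CO[Si](C)(C)C(C)(C)C)[C@]1(C)CCC(=O)ON2C(=O)c3ccccc3C2=O)ON4C(=O)c5ccccc5C4=O | intermediate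
22 | 1-(trimethylsilyl)propyne | CC#C[Si](C)(C)C | starting material
23 | (E)-geranyl bromide | CC(C)=CCC/C(C)=C/CBr | starting material
24 | 3-lithio-1-(trimethylsilyl)propyne | [Li]CC#C[Si](C)(C)C | intermediate
25 | (E)-(6,10-dimethylundeca-5,9-dien-1-yn-1-yl)trimethylsilane | C[Si](C)(C)C#CCC/C=C(\C)CCC=C(C)C | intermediate
26 | (E)-6,10-dimethylundeca-5,9-dien-1-yne | C#CCC/C=C(\C)CCC=C(C)C | intermediate
27 | dimethyl[(1E,5E)-2,6,10-trimethylundeca-1,5,9-trien-1-yl]alumane | C[Al](C)/C=C(\C)CC/C=C(\C)CCC=C(C)C | intermediate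
28 | (1E,5E)-1-iodo-2,6,10-trimethylundeca-1,5,9-triene | CC(C)=CCC/C(C)=C/CC/C(C)=C/I | intermediate
29 | tert-butyldimethylsilyl ether of the target, (1R,2R,3R) | CC(C)=CCC/C(C)=C/CC/C(C)=C/CC/C(C)=C/[C@@H]1[C@@H](CO[Si](C)(C)C(C)(C)C)[C@]1(C)CC/C=C(\C)CC/C=C(\C)CCC=C(C)C | intermediate
30 | [(1R,2R,3R)-2-methyl-3-[(1E,5E,9E)-2,6,10,14-tetramethylpentadeca-1,5,9,13-tetraen-1-yl]-2-[(3E,7E)-4,8,12-trimethyltrideca-3,7,11-trien-1-yl]cyclopropyl]methanol | CC(C)=CCC/C(C)=C/CC/C(C)=C/CC/C(C)=C/[C@@H]1[C@@H](CO)[C@]1(C)CC/C=C(\C)CC/C=C(\C)CCC=C(C)C | target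

Total step count: 18. Longest linear sequence: 16 (steps 1–14, 17 and 18).

Steps most likely to fail

1. Step 17. The Cc-arm radical may close in a 5-exo mode onto the neighbouring Ca alkene before nickel captures it. One radical or one ester may be reduced prematurely, so that only one arm couples. The iodide may dimerise reductively. The fallback sets out from 14 and returns at 29, building the Cc chain by a two-electron route and leaving only the Ca arm to the radical coupling. Alcohol 14 is oxidised with Dess–Martin periodinane to aldehyde 16, which is methylenated with Ph3P=CH2 (THF, −78 → 0 °C) to ethyl (E)-5-[(1R,2R,3R)-3-{[(tert-butyldimethylsilyl)oxy]methyl}-2-ethenyl-2-methylcyclopropyl]-4-methylpent-4-enoate F1. 9-BBN (THF, rt) should add to the vinyl group only, giving the B-alkyl borane F2. Suzuki–Miyaura coupling of F2 with 28 [PdCl2(dppf), AsPh3, Cs2CO3, DMF/THF/H2O, rt] should give the ethyl ester carrying the complete Cc trienyl chain F3. LiOH hydrolysis gives the carboxylic acid F4, and N-hydroxyphthalimide with N,N'-diisopropylcarbodiimide gives the mono(N-hydroxyphthalimide) ester F5. A single nickel-electrocatalytic alkenylation of F5 with 28 under the step 17 conditions then gives 29; its homoallylic radical has no alkene within five-ring reach.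

2. Step 5. The chiral catalyst may discriminate poorly between the faces of the 2-methyl-substituted E-alkene, and the carbene may dimerise. The fallback sets out from 6 and returns at 7. Cyclopropanation with Rh2(OAc)4 (CH2Cl2, slow addition) gives the racemate, i.e. 7 together with its enantiomer, the (1S,5R,6S)-lactone F6. The two are separated by preparative chromatography on a chiral stationary phase (cellulose tris(3,5-dimethylphenylcarbamate)), and 7 is carried on.

3. Step 9. Under acid and heat the cyclopropyl(alkenyl)carbinol may ionise to a cyclopropylcarbinyl/allyl cation, with ring opening or allylic transposition, and the hindered carbinol may rearrange slowly with thermal loss. The fallback sets out from 11 and returns at 13, using a base-mediated Ireland–Claisen rearrangement near room temperature. Acetylation of the secondary hydroxyl of 11 (Ac2O, DMAP, Et3N, CH2Cl2) gives the diacetate F7. Treatment with LDA and Me3SiCl (THF, −78 °C → rt) should rearrange the allylic silyl ketene acetal through the same chair, E-selective transition state, and aqueous work-up gives (E)-5-[(1R,2R,3R)-2-(acetoxymethyl)-3-{[(tert-butyldimethylsilyl)oxy]methyl}-2-methylcyclopropyl]-4-methylpent-4-enoic acid F8, the primary acetate being regenerated. Esterification (EtI, K2CO3, DMF) gives 13.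

Further compounds
F1 | step 17 | ethyl (E)-5-[(1R,2R,3R)-3-{[(tert-butyldimethylsilyl)oxy]methyl}-2-ethenyl-2-methylcyclopropyl]-4-methylpent-4-enoate | CCOC(=O)CC/C(C)=C/[C@@H]1[C@@H](CO[Si](C)(C)C(C)(C)C)[C@]1(C)C=C
F2 | step 17 | ethyl (E)-5-[(1R,2R,3R)-2-[2-(9-borabicyclo[3.3.1]nonan-9-yl)ethyl]-3-{[(tert-butyldimethylsilyl)oxy]methyl}-2-methylcyclopropyl]-4-methylpent-4-enoate | CCOC(=O)CC/C(C)=C/[C@@H]1[C@@H](CO[Si](C)(C)C(C)(C)C)[C@]1(C)CCB1C2CCCC1CCC2
F3 | step 17 | ethyl (E)-5-[(1R,2R,3R)-3-{[(tert-butyldimethylsilyl)oxy]methyl}-2-methyl-2-[(3E,7E)-4,8,12-trimethyltrideca-3,7,11-trien-1-yl]cyclopropyl]-4-methylpent-4-enoate | CCOC(=O)CC/C(C)=C/[C@@H]1[C@@H](CO[Si](C)(C)C(C)(C)C)[C@]1(C)CC/C=C(\C)CC/C=C(\C)CCC=C(C)C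
F4 | step 17 | (E)-5-[(1R,2R,3R)-3-{[(tert-butyldimethylsilyl)oxy]methyl}-2-methyl-2-[(3E,7E)-4,8,12-trimethyltrideca-3,7,11-trien-1-yl]cyclopropyl]-4-methylpent-4-enoic acid | OC(=O)CC/C(C)=C/[C@@H]1[C@@H](CO[Si](C)(C)C(C)(C)C)[C@]1(C)CC/C=C(\C)CC/C=C(\C)CCC=C(C)C
F5 | step 17 | 1,3-dioxoisoindolin-2-yl ester of F4 | O=C(CC/C(C)=C/[C@@H]1[C@@H](CO[Si](C)(C)C(C)(C)C)[C@]1(C)CC/C=C(\C)CC/C=C(\C)CCC=C(C)C)ON1C(=O)c2ccccc2C1=O
F6 | step 5 | (1S,5R,6S)-6-{[(tert-butyldimethylsilyl)oxy]methyl}-5-methyl-3-oxabicyclo[3.1.0]hexan-2-one | O=C1[C@H]2[C@H](CO[Si](C)(C)C(C)(C)C)[C@@]2(C)CO1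
F7 | step 9 | {(1S,2R,3R)-3-[1-(acetyloxy)-2-methylprop-2-en-1-yl]-2-{[(tert-butyldimethylsilyl)oxy]methyl}-1-methylcyclopropyl}methyl acetate (carbinol epimers) | C=C(C)C(OC(C)=O)[C@@H]1[C@@H](CO[Si](C)(C)C(C)(C)C)[C@]1(C)COC(C)=O
F8 | step 9 | (E)-5-[(1R,2R,3R)-2-(acetoxymethyl)-3-{[(tert-butyldimethylsilyl)oxy]methyl}-2-methylcyclopropyl]-4-methylpent-4-enoic acid | OC(=O)CC/C(C)=C/[C@@H]1[C@@H](CO[Si](C)(C)C(C)(C)C)[C@]1(C)COC(C)=O
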